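The side product moved while the target stayed level in both earlier runs, so I compared two amounts: side product at 3.00 min, 42.5% of the charge in the dawn run and 42.7% in the autumn run, which had 1.50 times the charge. Their ratio was 1.00; I call it the charge factor, the share formed at a fixed time at the higher charge over that at the lower. The two readings lay 0.2 percentage points apart against a scatter of 0.5 points, so I read the factor as one: first order, with each share of the charge following the same curve in these runs.

| flask | substrate | remark | time |
|---|---|---|---|
| dawn | 1 mM | run made earlier |  |
| autumn | 1.5 mM | run made earlier |  |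
| flask | 2.0 mM |  | 2.5 min |

| run | time / min | target / % | side product / % |
|---|---|---|---|
| dawn | 0.250 | 36.1 | 7.1 |
| dawn | 0.417 | 34.9 | 12.7 |
| dawn | 0.833 | 36.0 | 20.6 |
| dawn | 1.50 | 34.2 | 30.4 |
| dawn | 3.00 | 35.4 | 42.5 |
| autumn | 0.667 | 35.6 | 18.7 |
| autumn | 1.33 | 35.7 | 29.5 |
| autumn | 2.00 | 36.4 | 36.4 |
| autumn | 2.50 | 36.1 | 38.8 |
| autumn | 3.00 | 35.5 | 42.7 |

(standard deviation of a reading: 0.5 percentage points)

- ratio of target to side product at 0.20 s
- ratio of target to side product at 2.5 min



I therefore let the autumn readings at 2.5 min stand for the flask at 2.0 mM: target over side product, divided by the factor, gave 0.926. The earliest reading came at 0.250 min, so I had no figure of my own for 0.20 s.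

The forecast differed from me, with 0.91 late and 340 early, noting that “the burst's timescale is unresolved”.

The flask gave 77.6 and 0.903.

    substrate → intermediate A (k = 0.200 s⁻¹)
    intermediate A ⇌ intermediate B (K = 7.80, k = 3.60 s⁻¹)
    substrate → target (k = 0.110 s⁻¹)
    intermediate A → side product (k = 0.0880 s⁻¹)
    intermediate B ⇌ intermediate C (K = 0.550, k = 0.0110 s⁻¹)
    intermediate C ⇌ intermediate D (K = 0.490, k = 1.80 s⁻¹)

In this flask, substrate fed the target and had fallen to 0.956% of its charge at 0.250 min, and the target stood at 35.5% at 2.50 min. Intermediate A went on passing into side product while intermediate B fell from 44.6% at 0.250 min to 11.1% at 2.50 min.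

For the neighbour flask at 8.0 mM, the factor 1.00 put the ratio at 2.5 min at 0.903. The computed ratios there are 0.903 at 2.5 min and 77.6 at 0.20 s.

The numbers in the tables were generated by integration with constants of no real substance; scatter was added.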